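Readings and results were computed from invented constants; noise was put on by code.

Start from the balance.

| flask | substrate | remark | time |
|---|---|---|---|
| Thursday's | 0.043 M | run made earlier |  |
| Monday's | 0.17 M | run made earlier |  |
| flask | 0.085 M |  | 30 h |

| run | time / h | target / % | substrate / % |
|---|---|---|---|
| Thursday's | 0.333 | 3.4 | 98.4 |
| Thursday's | 1.00 | 9.9 | 83.2 |
| Thursday's | 3.00 | 11.7 | 23.6 |
| Thursday's | 10.0 | 0.6 | 11.3 |
| Thursday's | 30.0 | 0 | 3.9 |
| Monday's | 0.333 | 17.2 | 80.2 |
| Monday's | 1.00 | 39.6 | 1.7 |
| Monday's | 3.00 | 0 | 0 |
| Monday's | 10.0 | 2.3 | 1.2 |
| Monday's | 30.0 | 0 | 0 |

(scatter of a reading: 1 percentage point)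

- the analysis behind the earlier runs scatters by 1 percentage point, standard deviation

- the best time, 30 h at the latest, for target
- the amount of target, in percent of the substrate charged, at that time

1. The S-shaped substrate curves suggest autocatalysis, substrate and target giving more target, with target lost by a step of its own. If so, target stops rising when substrate falls to one concentration, the same for each charge, and you can read that concentration without any fit.

2. On that picture, the share of the charge missing from both readings equals this concentration over the charge, times the logarithm of charged over remaining substrate, so Thursday's run at 3.00 h gives 0.0193 M and Monday's run at 1.00 h gives 0.0245 M.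

3. The second way uses rates, not the balance: between 0.333 h and 1.00 h in Thursday's run, logarithmic substrate loss of 0.252 h⁻¹ and target gain of 1.60 h⁻¹, with mean amounts, give 0.0208 M. These are different readings, and the value lies between the other two , so I trust the middle in logarithms of the balance values, the break-even concentration, on this picture the substrate level at which target stops rising, here as a reading: 0.0217 M.

4. Setting remaining substrate to this level in the balance gives your flask 39.6%. Its charge lies midway in logarithms between the two runs, so I take the middle in logarithms of the times at which Thursday's and Monday's runs, interpolated between readings, reach that level, 1.79 h and 0.651 h, which is 1.08 h.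

5. The forecast says 1.2 h and 26%, lower in amount than my reckoning, holding that at higher concentration “formation outruns decay”.

6. The flask gives 41.3% of target at 1.11 h, by this scheme:

    substrate + target → 2 target (k = 1.40 M⁻¹ min⁻¹)
    substrate → target (k = 7.30 × 10⁻⁴ min⁻¹)
    target → over-reaction product (k = 0.0300 min⁻¹)

At that moment substrate in the flask stands at 24.8% of the charge, which is 0.0211 M against the break-even concentration of 0.0217 M. Put into the balance for the neighbour flask charged with 0.14 M, the break-even concentration gives 55.6% of target, and that neighbour's best is 56.5%.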